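Through the run, the charge of solid substrate stayed divided among solid, starting material, target and cross product, and the charge of partner among partner, target, second product and dormant form.

    starting material + partner ⇌ target (K1 = 3.0 M⁻¹, k1 = 0.0040 M⁻¹ min⁻¹)
    second substrate + partner → second product (k2 = 0.0014 M⁻¹ min⁻¹)
    starting material + second substrate → cross product (k3 = 0.0053 M⁻¹ min⁻¹)
    partner ⇌ dormant form (K4 = 0.19, k4 = 8.6 × 10⁻⁵ min⁻¹)
    solid substrate ⇌ starting material, rate k5*(cs5 - [starting material]) while solid is left; crystals form when [starting material] > cs5 (cs5 = 0.19 M, k5 = 0.0013 min⁻¹)

solid substrate 0.20 M; partner 0.240 M; second substrate 0.200 M; time 15 d

1. part of the solid substrate that has turned into other species by 15 d (what has only dissolved does not count)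
2. amount of target at 15 d, in percent of the solid substrate charged
3. amount of cross product at 15 d, in percent of the solid substrate charged

- solid, in amounts per volume of the solution: solid substrate
- at the start none of the solid substrate is in solution
- what has only dissolved of solid substrate counts as not reacted
- run time (flask): 15 d

One thing in this flask looked contradictory. By step 1 alone, starting material has a forward half-life of 0.50 d, far shorter than the run of 15 d, yet K1 times the charged partner is 0.72, which puts target below starting material. The two go together: the half-life counts the forward rate and not the way back, while at balance the ratio of target to starting material is K1[partner]. So I needed the free [partner].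

The solid needs about 0.562 d at full dissolving rate, far shorter than the run, so I counted it dissolved. Second substrate has a half-life of 1.4 d by step 2 alone, so I let its 0.200 M end as cross product and second product. They share it by the rate ratio k3[starting material]/k2[partner], the selectivity factor, which starts at zero and rises as the first solid dissolves. With [starting material] at half the solid charge and [partner] as charged, I took the factor as 1.58, giving cross product 0.122 M and second product 0.0776 M.

Dormant form follows as K4[partner], its relaxation half-life of 0.894 d being far shorter than the run. Neglecting target, the partner balance gave [partner] 0.136 M. Target then took 0.0225 M, leaving 0.118 M. That made 0.353 the holding ratio, K1 times free [partner], target per starting material at balance. My reckoning was thus 10.1 % target, 61.2 % cross product and 71.3 % conversion.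

The forecast gave 70 %, 10.5 % and 60 %, in its words: “The target re-equilibrates quickly”. The flask gave 71.8 % conversion, 10.2 % target and 61.6 % cross product, and ten times the time showed 71.8 %, 10.2 % and 61.6 %. At 15.0 d this flask held 50.0 % of its partner, so K1[partner] was 0.360 against my 0.353, and target over starting material read 0.360. The neighbour charged with 0.96 M of partner kept 60.6 % of it, so its holding ratio was 1.75, and its target over starting material read 1.75.

(The numbers of this flask stand for no real mixture; the rest is arithmetic.)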